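**Plan**
- Retrosynthesis: cut the C-6 angelate (ester formation with inversion), then the two lactone bonds C-5–Cα and C-4–O together with the exocyclic methylene, then the ring bond C-5–C-6 and the C-1=C-2 alkene.
- Forward: the chain C-1 to C-6 comes from geraniol; a Wittig reaction sets the trisubstituted alkene; a Nozaki–Hiyama–Kishi closure gives the ten-membered ring; one oxidative radical step then adds both five-membered lactones; the tether lactone is opened again.
- Enabling feature: the E-alkene C-4=C-5 of the ten-membered ring is allylic to the C-6 oxygen. A malonyl radical hung on O-6 reaches C-5 through a five-membered transition state, and the C-4 radical left behind is captured by the free carboxyl.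
- Helpers: the malonyl tether supplies Cα and the lactone carbonyl; one of its two carbonyls leaves as CO2 when the methylene is made; the anchoring C-6 oxygen is freed and replaced with inversion by the angelate.
- Stereochemistry: C-8 from Sharpless epoxidation; C-6 from CBS reduction (S), inverted at the end (R); C-5 from tether delivery; C-4 from the E-alkene geometry.

Key step: step 16

Remark: the carbocycle is numbered C-1 to C-10 with C-1=C-2 the trisubstituted alkene (C-2 bears CH2OAc), C-4 the lactone carbinol, C-5 the ring-fusion carbon, C-6 the angelate carbon and C-8 the tertiary carbinol; Cα is the lactone carbon next to the carbonyl.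
Remark: tether delivery is expected trans to the C-6 ring bond, so the C-6 carbinol is made S and inverted in the last step; compounds 7, 8, 21, 24 and 31 are taken as commercial.

Step 1
Reactants: 1 geraniol
Product: 2 (2S,3S)-2,3-epoxygeraniol
Conditions: Ti(OiPr)4 (cat.), L-(+)-diethyl tartrate, tBuOOH, 4 Å MS, CH2Cl2, −20 °C
Reagents that add atoms: tert-butyl hydroperoxide, CC(C)(C)OO
Why: Sharpless asymmetric epoxidation acts only on the allylic alkene, and the L-tartrate ligand sets the (2S,3S) epoxide whose C-3 becomes C-8 of the target.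

Step 2
Reactants: 2 (2S,3S)-2,3-epoxygeraniol
Product: 3 (3S)-3,7-dimethyloct-6-ene-1,3-diol
Conditions: NaAlH2(OCH2CH2OMe)2, THF, 0 °C
Reagents that add atoms: none
Why: hydroxyl-directed hydride delivery opens the 2,3-epoxy alcohol at C-2, so the tertiary C–O bond and its configuration are kept and a 1,3-diol results.

Step 3
Reactants: 3 (3S)-3,7-dimethyloct-6-ene-1,3-diol
Product: 4 (3S)-3,7-dimethyl-1,3-bis(triethylsilyloxy)oct-6-ene
Conditions: Et3SiOTf, 2,6-lutidine, CH2Cl2, −78 to 0 °C
Reagents that add atoms: triethylsilyl trifluoromethanesulfonate, CC[Si](CC)(CC)OS(=O)(=O)C(F)(F)F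
Why: the silyl triflate silylates both the primary and the hindered tertiary hydroxyl.

Step 4
Reactants: 4 (3S)-3,7-dimethyl-1,3-bis(triethylsilyloxy)oct-6-ene
Product: 6 (4S)-4-methyl-4,6-bis(triethylsilyloxy)hexanal, via secondary ozonide 5 (not isolated)
Conditions: O3, CH2Cl2, −78 °C; then PPh3, −78 to 23 °C
Reagents that add atoms: ozone, [O-][O+]=O
Why: ozonolysis with reductive work-up cleaves the only alkene to the aldehyde (the future C-1) and acetone, and silyl ethers tolerate it.

Step 5
Reactants: 7 ethyl (triphenylphosphoranylidene)acetate, 8 propargyl bromide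
Product: 10 ethyl 2-(triphenylphosphoranylidene)pent-4-ynoate, via phosphonium bromide 9 (not isolated)
Conditions: EtOAc, reflux; then aq. NaOH, CH2Cl2, 0 °C
Reagents that add atoms: none
Why: C-alkylation of the stabilized ylide followed by deprotonation of the phosphonium salt gives the α-propargyl stabilized ylide.

Step 6
Reactants: 6 (4S)-4-methyl-4,6-bis(triethylsilyloxy)hexanal, 10 ethyl 2-(triphenylphosphoranylidene)pent-4-ynoate
Product: 11 ethyl (2E,6S)-6-methyl-2-(prop-2-yn-1-yl)-6,8-bis(triethylsilyloxy)oct-2-enoate
Conditions: toluene, 90 °C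
Reagents that add atoms: none
Why: the Wittig reaction of an α-substituted stabilized ylide places the ester trans to the chain, which is the geometry in which the two future ring bonds at C-1=C-2 are cis.

Step 7
Reactants: 11 ethyl (2E,6S)-6-methyl-2-(prop-2-yn-1-yl)-6,8-bis(triethylsilyloxy)oct-2-enoate
Product: 12 (2E,6S)-6-methyl-2-(prop-2-yn-1-yl)-6,8-bis(triethylsilyloxy)oct-2-en-1-ol
Conditions: iBu2AlH, CH2Cl2, −78 °C
Reagents that add atoms: none
Why: 1,2-reduction of the enoate gives the allylic alcohol without touching the alkyne or the silyl ethers.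

Step 8
Reactants: 12 (2E,6S)-6-methyl-2-(prop-2-yn-1-yl)-6,8-bis(triethylsilyloxy)oct-2-en-1-ol
Product: 14 (2E,6S)-2-[(2E)-3-iodoprop-2-en-1-yl]-6-methyl-6,8-bis(triethylsilyloxy)oct-2-en-1-ol, via alkenylzirconocene 13 (not isolated)
Conditions: Cp2Zr(H)Cl (2.5 equiv), THF, 23 °C; then I2, 0 °C
Reagents that add atoms: iodine, II
Why: syn hydrozirconation of the terminal alkyne puts zirconium on the terminal carbon, and iodination with retention gives the E-vinyl iodide; the extra hydride is consumed by the hydroxyl.

Step 9
Reactants: 14 (2E,6S)-2-[(2E)-3-iodoprop-2-en-1-yl]-6-methyl-6,8-bis(triethylsilyloxy)oct-2-en-1-ol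
Product: 15 (2E,6S)-2-[(2E)-3-iodoprop-2-en-1-yl]-6-methyl-6,8-bis(triethylsilyloxy)oct-2-en-1-yl acetate
Conditions: Ac2O, pyridine, DMAP (cat.), CH2Cl2, 0 °C
Reagents that add atoms: acetic anhydride, CC(=O)OC(C)=O
Why: acetylation protects the only free hydroxyl so that it survives the oxidations that follow.

Step 10
Reactants: 15 (2E,6S)-2-[(2E)-3-iodoprop-2-en-1-yl]-6-methyl-6,8-bis(triethylsilyloxy)oct-2-en-1-yl acetate
Product: 16 (2E,6S)-2-[(2E)-3-iodoprop-2-en-1-yl]-6-methyl-8-oxo-6-(triethylsilyloxy)oct-2-en-1-yl acetate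
Conditions: (COCl)2, DMSO, CH2Cl2, −78 to −40 °C; then Et3N
Reagents that add atoms: none
Why: Swern conditions cleave and oxidize a primary triethylsilyl ether directly to the aldehyde, while the tertiary silyl ether, the acetate and the vinyl iodide stay intact.

Step 11
Reactants: 16 (2E,6S)-2-[(2E)-3-iodoprop-2-en-1-yl]-6-methyl-8-oxo-6-(triethylsilyloxy)oct-2-en-1-yl acetate
Product: 17 [(1E,4E,8S)-6-hydroxy-8-methyl-8-(triethylsilyloxy)cyclodeca-1,4-dien-2-yl]methyl acetate (both C-6 epimers)
Conditions: CrCl2 (excess), NiCl2 (cat.), DMSO/THF, high dilution, 23 °C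
Reagents that add atoms: none
Why: in the Nozaki–Hiyama–Kishi closure zerovalent nickel inserts into the vinyl iodide, the vinyl group passes to trivalent chromium and adds to the aldehyde, closing the ten-membered ring with the E geometry kept; the new carbinol is corrected in steps 12 and 13.

Step 12
Reactants: 17 [(1E,4E,8S)-6-hydroxy-8-methyl-8-(triethylsilyloxy)cyclodeca-1,4-dien-2-yl]methyl acetate
Product: 18 [(1E,4E,8S)-8-methyl-6-oxo-8-(triethylsilyloxy)cyclodeca-1,4-dien-2-yl]methyl acetate
Conditions: Dess–Martin periodinane, NaHCO3, CH2Cl2, 0 °C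
Reagents that add atoms: none
Why: buffered oxidation of the allylic alcohol converges both epimers on one enone without moving the skipped diene into conjugation.

Step 13
Reactants: 18 [(1E,4E,8S)-8-methyl-6-oxo-8-(triethylsilyloxy)cyclodeca-1,4-dien-2-yl]methyl acetate
Product: 19 [(1E,4E,6S,8S)-6-hydroxy-8-methyl-8-(triethylsilyloxy)cyclodeca-1,4-dien-2-yl]methyl acetate
Conditions: (R)-2-methyl-CBS-oxazaborolidine, catecholborane, toluene, −78 °C
Reagents that add atoms: none
Why: in the Corey–Bakshi–Shibata reduction the alkenyl group acts as the large substituent, so the R catalyst should give the 6S allylic alcohol under reagent control, and catecholborane at low temperature avoids hydroboration.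

Step 14
Reactants: 19 [(1E,4E,6S,8S)-6-hydroxy-8-methyl-8-(triethylsilyloxy)cyclodeca-1,4-dien-2-yl]methyl acetate
Product: 20 [(1E,4E,6S,8S)-6,8-dihydroxy-8-methylcyclodeca-1,4-dien-2-yl]methyl acetate
Conditions: HF·pyridine, pyridine, THF, 0 °C
Reagents that add atoms: none
Why: fluoride removes the tertiary silyl ether without touching the acetate, freeing the C-8 hydroxyl that later steers the choice of lactone.

Step 15
Reactants: 20 [(1E,4E,6S,8S)-6,8-dihydroxy-8-methylcyclodeca-1,4-dien-2-yl]methyl acetate, 21 Meldrum's acid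
Product: 22 hydrogen malonate of 20 at the C-6 oxygen
Conditions: toluene, 80 °C
Reagents that add atoms: none
Why: the secondary allylic hydroxyl opens Meldrum's acid to the malonic half-ester with loss of acetone, and the tertiary hydroxyl is too hindered to react.

Step 16
Reactants: 22 hydrogen malonate of 20 at the C-6 oxygen
Product: 23 bis-lactone in which Cα is bonded to C-5 and carries two lactone carbonyls, one closed on O-6 and one on the new C-4 oxygen
Conditions: Mn(OAc)3·2H2O (2.5 equiv), KOAc, AcOH, degassed, 25 to 40 °C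
Reagents that add atoms: none
Why: the trivalent manganese enolate of the malonic half-acid gives the α-radical, which adds by 5-exo-trig closure to C-5, the near carbon of the E-alkene; the C-4 radical is then oxidized inside the manganese carboxylate so that the free carboxyl oxygen bonds to C-4 in a second five-membered closure, and the C-5–Cα and C-4–O bonds form in one operation. The closest known reaction type is the Mn(OAc)3-mediated oxidative radical cyclization–lactonization of allylic malonates and malonic half-acids to fused bis-γ-lactones. C-5 is set by the C-6 stereocenter through the ester tether, with the ring bond C-6–C-7 and C-4 trans on the new lactone as is usual for 4-substituted hex-5-enyl-type radicals; C-4 follows from the E geometry, because the carboxyl closes on the face that already carries Cα while C-3 stays anti to C-6 (trans ring fusion); Cα becomes cis-fused and is erased in step 18. The step needs site selectivity for the disubstituted over the trisubstituted alkene and for C-5 over C-4, both secured by the five-membered tether, and lactonization instead of loss of a C-3 hydrogen, which is favoured by leaving out a copper co-oxidant.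

Step 17
Reactants: 23 bis-lactone, 24 Eschenmoser's salt
Product: 26 Cα-[(trimethylammonio)methyl] bis-lactone iodide, via Mannich base 25 (not isolated)
Conditions: iPr2NEt, CH2Cl2, 0 to 23 °C; then MeI, MeCN, 23 °C
Reagents that add atoms: iodomethane, CI
Why: the acidic malonate-type C–H at Cα undergoes the Mannich reaction on the convex face, and quaternization turns the amine into a leaving group for the later fragmentation.

Step 18
Reactants: 26 Cα-[(trimethylammonio)methyl] bis-lactone iodide
Product: 28 α-methylene γ-lactone closed on O-4 with O-6 and O-8 tied as a cyclic phenylboronate and a free CH2OH on C-2, via lithium acrylate 27 (not isolated)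
Conditions: LiOH, THF/H2O, 0 to 23 °C; 1 M HCl to pH 4, 0 °C, EtOAc; then PhB(OH)2, MgSO4, CH2Cl2, 23 to 40 °C
Reagents that add atoms: phenylboronic acid, OB(O)c1ccccc1; lithium hydroxide, [Li+].[OH-]
Why: hydroxide opens the quaternary bis-lactone, the β-ammonium carboxylate fragments (Grob-type decarboxylative elimination) to the acrylate and the second lactone and the acetate are saponified; after acidification the boronic acid binds the 1,3-diols reversibly, and only the O-6/O-8 boronate leaves a γ-hydroxyl (O-4) free to lactonize irreversibly, so the material should drain into the C-4 lactone.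

Step 19
Reactants: 28 phenylboronate lactone
Product: 30 C-6 epimer of the de-angeloyl target (α-methylene lactone on O-4, CH2OAc on C-2, free 6S and C-8 hydroxyls), via boronate acetate 29 (not isolated)
Conditions: Ac2O, pyridine, DMAP (cat.), CH2Cl2, 0 °C; then 2,2-dimethylpropane-1,3-diol, THF, 23 °C
Reagents that add atoms: acetic anhydride, CC(=O)OC(C)=O
Why: with O-6 and O-8 masked in the boronate, only the primary allylic hydroxyl is acetylated, and exchange with a primary 1,3-diol then releases the secondary/tertiary diol.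

Step 20
Reactants: 30 C-6 epimer of the de-angeloyl target, 31 angelic acid
Product: 32 target CNP0270682.1
Conditions: PPh3, DIAD, toluene, 0 to 23 °C
Reagents that add atoms: none
Why: in the Mitsunobu esterification the C-6 hydroxyl is activated as the alkoxyphosphonium ion and displaced by angelate with inversion, turning the 6S carbinol into the 6R angelate; the tertiary hydroxyl does not react and the neutral conditions should not isomerize the Z-ester.

**Compound list**
1 | geraniol | CC(C)=CCC/C(C)=C/CO | starting material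
2 | (2S,3S)-2,3-epoxygeraniol | CC(C)=CCC[C@]1(C)O[C@H]1CO | intermediate
3 | (3S)-3,7-dimethyloct-6-ene-1,3-diol | CC(C)=CCC[C@](C)(O)CCO | intermediate
4 | (3S)-3,7-dimethyl-1,3-bis(triethylsilyloxy)oct-6-ene | CC(C)=CCC[C@](C)(O[Si](CC)(CC)CC)CCO[Si](CC)(CC)CC | intermediate
5 | secondary ozonide of 4 (1,2,4-trioxolane, ring carbon unspecified) | CC1(C)OOC(CC[C@](C)(O[Si](CC)(CC)CC)CCO[Si](CC)(CC)CC)O1 | intermediate (not isolated)
6 | (4S)-4-methyl-4,6-bis(triethylsilyloxy)hexanal | O=CCC[C@](C)(O[Si](CC)(CC)CC)CCO[Si](CC)(CC)CC | intermediate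
7 | ethyl (triphenylphosphoranylidene)acetate | CCOC(=O)C=P(c1ccccc1)(c1ccccc1)c1ccccc1 | starting material
8 | propargyl bromide | C#CCBr | starting material
9 | (1-ethoxy-1-oxopent-4-yn-2-yl)triphenylphosphonium bromide | CCOC(=O)C(CC#C)[P+](c1ccccc1)(c1ccccc1)c1ccccc1.[Br-] | intermediate (not isolated)
10 | ethyl 2-(triphenylphosphoranylidene)pent-4-ynoate | CCOC(=O)C(CC#C)=P(c1ccccc1)(c1ccccc1)c1ccccc1 | intermediate
11 | ethyl (2E,6S)-6-methyl-2-(prop-2-yn-1-yl)-6,8-bis(triethylsilyloxy)oct-2-enoate | CCOC(=O)/C(CC#C)=C/CC[C@](C)(O[Si](CC)(CC)CC)CCO[Si](CC)(CC)CC | intermediate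
12 | (2E,6S)-6-methyl-2-(prop-2-yn-1-yl)-6,8-bis(triethylsilyloxy)oct-2-en-1-ol | OC/C(CC#C)=C/CC[C@](C)(O[Si](CC)(CC)CC)CCO[Si](CC)(CC)CC | intermediate
13 | (E)-alkenylzirconocene chloride of 12, zirconium alkoxide at O-1 | Cl[Zr](OC/C(C/C=C/[Zr](Cl)(C1C=CC=C1)C1C=CC=C1)=C/CC[C@](C)(O[Si](CC)(CC)CC)CCO[Si](CC)(CC)CC)(C1C=CC=C1)C1C=CC=C1 | intermediate (not isolated)
14 | (2E,6S)-2-[(2E)-3-iodoprop-2-en-1-yl]-6-methyl-6,8-bis(triethylsilyloxy)oct-2-en-1-ol | OC/C(C/C=C/I)=C/CC[C@](C)(O[Si](CC)(CC)CC)CCO[Si](CC)(CC)CC | intermediate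
15 | acetate of 14 | CC(=O)OC/C(C/C=C/I)=C/CC[C@](C)(O[Si](CC)(CC)CC)CCO[Si](CC)(CC)CC | intermediate
16 | (2E,6S)-2-[(2E)-3-iodoprop-2-en-1-yl]-6-methyl-8-oxo-6-(triethylsilyloxy)oct-2-en-1-yl acetate | CC(=O)OC/C(C/C=C/I)=C/CC[C@](C)(O[Si](CC)(CC)CC)CC=O | intermediate
17 | [(1E,4E,8S)-6-hydroxy-8-methyl-8-(triethylsilyloxy)cyclodeca-1,4-dien-2-yl]methyl acetate, both C-6 epimers (C-1=C-2 has its ring bonds cis, C-4=C-5 trans) | C1[C@](C)(O[Si](CC)(CC)CC)CC(O)/C=C/C/C(COC(C)=O)=C\C1 | intermediate
18 | [(1E,4E,8S)-8-methyl-6-oxo-8-(triethylsilyloxy)cyclodeca-1,4-dien-2-yl]methyl acetate | C1[C@](C)(O[Si](CC)(CC)CC)CC(=O)/C=C/C/C(COC(C)=O)=C\C1 | intermediate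
19 | [(1E,4E,6S,8S)-6-hydroxy-8-methyl-8-(triethylsilyloxy)cyclodeca-1,4-dien-2-yl]methyl acetate | C1[C@](C)(O[Si](CC)(CC)CC)C[C@H](O)/C=C/C/C(COC(C)=O)=C\C1 | intermediate
20 | [(1E,4E,6S,8S)-6,8-dihydroxy-8-methylcyclodeca-1,4-dien-2-yl]methyl acetate | C1[C@](C)(O)C[C@H](O)/C=C/C/C(COC(C)=O)=C\C1 | intermediate
21 | Meldrum's acid (2,2-dimethyl-1,3-dioxane-4,6-dione) | CC1(C)OC(=O)CC(=O)O1 | starting material
22 | hydrogen malonate of 20 at the C-6 oxygen | C1[C@](C)(O)C[C@H](OC(=O)CC(=O)O)/C=C/C/C(COC(C)=O)=C\C1 | intermediate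
23 | bis-lactone: Cα on C-5 with lactone carbonyls closed on O-6 and on O-4; H-Cα and H-5 cis; C-3 and C-7 on the convex face; CH2OAc on C-2 and OH on C-8 unchanged | O=C1O[C@@H]2C/C(COC(C)=O)=C\CC[C@](C)(O)C[C@@H]3OC(=O)[C@@H]1[C@@H]23 | intermediate
24 | Eschenmoser's salt (N,N-dimethylmethyleneiminium iodide) | C=[N+](C)C.[I-] | starting material
25 | Cα-(dimethylaminomethyl) bis-lactone | O=C1O[C@@H]2C/C(COC(C)=O)=C\CC[C@](C)(O)C[C@@H]3OC(=O)[C@]1(CN(C)C)[C@@H]23 | intermediate (not isolated)
26 | Cα-[(trimethylammonio)methyl] bis-lactone iodide | O=C1O[C@@H]2C/C(COC(C)=O)=C\CC[C@](C)(O)C[C@@H]3OC(=O)[C@]1(C[N+](C)(C)C)[C@@H]23.[I-] | intermediate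
27 | lithium acrylate on C-5 with free hydroxyls on C-4, C-6, C-8 and on the C-2 CH2OH | C1[C@](C)(O)C[C@H](O)[C@@H](C(=C)C(=O)[O-])[C@H](O)C/C(CO)=C\C1.[Li+] | intermediate (not isolated)
28 | α-methylene γ-lactone on O-4, O-6/O-8 cyclic phenylboronate, free CH2OH on C-2 | C=C1C(=O)O[C@@H]2C/C(CO)=C\CC[C@](C)(OB3c4ccccc4)C[C@H](O3)[C@@H]12 | intermediate
29 | acetate of 28 | C=C1C(=O)O[C@@H]2C/C(COC(C)=O)=C\CC[C@](C)(OB3c4ccccc4)C[C@H](O3)[C@@H]12 | intermediate (not isolated)
30 | C-6 epimer of the de-angeloyl target (6S hydroxyl; C-4, C-5 and C-8 as in the target) | C=C1C(=O)O[C@@H]2C/C(COC(C)=O)=C\CC[C@](C)(O)C[C@H](O)[C@@H]12 | intermediate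
31 | angelic acid, (2Z)-2-methylbut-2-enoic acid | C/C=C(/C)C(=O)O | starting material
32 | CNP0270682.1 | C=C1C(=O)O[C@@H]2C/C(COC(C)=O)=C\CC[C@](C)(O)C[C@@H](OC(=O)/C(C)=C\C)[C@@H]12 | target

Total step count: 20. Longest linear sequence: 19 steps (steps 1 to 4 and 6 to 20 from geraniol).

**Steps most likely to fail**

Step 16. The cascade may stop after the first ring closure (hydrogen abstraction by the C-4 radical, loss of a C-3 hydrogen to a diene, or transannular capture by the C-8 hydroxyl), and delivery to C-5 may leak to the cis mode. The fallback sets out from 20 and separates the two bond formations. Acylation with methyl 3-chloro-3-oxopropanoate and pyridine should give the mixed methyl malonate F1, and diazo transfer with 4-acetamidobenzenesulfonyl azide and Et3N the diazomalonate F2. Rh2(OAc)4-catalysed intramolecular cyclopropanation of the E-alkene should give the cyclopropane-fused lactone F3, in which Cα is bonded to both C-5 and C-4. MgI2 in THF should open the activated cyclopropane at C-4 with inversion to the iodide F4. On warming in toluene the ester carbonyl oxygen displaces iodide with a second inversion and loss of iodomethane, and the route is rejoined at 23.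

Step 18. Lactonization may close on the C-6 hydroxyl before the boronate is in place, and hydroxide may add to the methylene lactone formed in passing. The fallback sets out from 26 and avoids full saponification. Aqueous NaHCO3 in THF opens only one lactone before fragmentation, so the acetate survives and 30 should form together with its lactone regioisomer F5 (lactone on O-6, free C-4 hydroxyl). The mixture is treated with 2-methoxypropene and pyridinium p-toluenesulfonate, then catalytic DBU; acyl migration interconverts the two lactones while only 30 is drained as its 6,8-O-isopropylidene acetal F6. Aqueous acetic acid then returns 30, so the route is rejoined at 30 and step 19 is bypassed.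

Step 20. Displacement at the hindered C-6 carbinol may be slow, elimination toward C-7 may compete, and the phosphine may add to the methylene lactone. The fallback sets out from 30 and separates inversion from angelate formation. A Mitsunobu reaction with the more acidic chloroacetic acid should give the inverted chloroacetate F7. Thiourea and NaHCO3 in ethanol remove the chloroacetyl group in the presence of the acetate to give the 6R alcohol F8. Yamaguchi esterification with 31 (2,4,6-trichlorobenzoyl chloride, Et3N, DMAP, toluene) then gives 32.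

Further compounds
F1 | step 16 | methyl malonate of 20 at the C-6 oxygen | C1[C@](C)(O)C[C@H](OC(=O)CC(=O)OC)/C=C/C/C(COC(C)=O)=C\C1
F2 | step 16 | diazomalonate of 20 at the C-6 oxygen | C1[C@](C)(O)C[C@H](OC(=O)C(=[N+]=[N-])C(=O)OC)/C=C/C/C(COC(C)=O)=C\C1
F3 | step 16 | cyclopropane-fused lactone (Cα bonded to C-5 and C-4, methyl ester on Cα, lactone on O-6) | COC(=O)[C@]12C(=O)O[C@H]3C[C@@](C)(O)CC/C=C(COC(C)=O)\C[C@@H]1[C@H]23
F4 | step 16 | C-4 iodide with lactone on O-6 and methyl ester on Cα | COC(=O)C1C(=O)O[C@H]2C[C@@](C)(O)CC/C=C(COC(C)=O)\C[C@H](I)[C@H]12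
F5 | step 18 | lactone regioisomer of 30 (α-methylene lactone on O-6, free C-4 hydroxyl) | C=C1C(=O)O[C@H]2C[C@@](C)(O)CC/C=C(COC(C)=O)\C[C@@H](O)[C@H]12
F6 | step 18 | 6,8-O-isopropylidene acetal of 30 | C=C1C(=O)O[C@@H]2C/C(COC(C)=O)=C\CC[C@@]3(C)C[C@H](OC(C)(C)O3)[C@@H]12
F7 | step 20 | 6R chloroacetate of the de-angeloyl target | C=C1C(=O)O[C@@H]2C/C(COC(C)=O)=C\CC[C@](C)(O)C[C@@H](OC(=O)CCl)[C@@H]12
F8 | step 20 | de-angeloyl target with 6R hydroxyl | C=C1C(=O)O[C@@H]2C/C(COC(C)=O)=C\CC[C@](C)(O)C[C@@H](O)[C@@H]12
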